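**Strategy.** The seven-membered ring (ring B) is disconnected at its only olefin, C7=C8 (daucane numbering: C1 angular-methyl carbon, C4 isopropyl carbinol, C5 ring-fusion CH, C6 ester carbinol, C9 carbinol). Because C6 and C9 are both allylic carbinols flanking this trisubstituted alkene, the ring can be closed last by ring-closing metathesis of a vinyl carbinol ester arm on C5 and an isopropenyl carbinol arm on C1, trans-disposed on a fully substituted cyclopentane. In one operation the metathesis forms ring B and delivers the target itself, with all five stereocentres, the free hydroxyls and the anisoate already in place. The precursor arises from a cyclopentenone by asymmetric conjugate addition, aldol, isopropyl addition and epoxide isomerisation.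

Key step: step 8

Remark: for each catalyst-controlled step (2, 3, 6) the catalyst antipode predicted by its accepted facial model is assumed; all three catalysts are available in both enantiomeric forms.

**Step 1**
Reactants: 1 3-bromocyclopent-2-en-1-one; 2 tributyl(3-methylbut-2-en-1-yl)stannane
Product: 3 3-(3-methylbut-2-en-1-yl)cyclopent-2-en-1-one
Conditions: Pd(PPh3)4 (5 mol%), LiCl, DMF, 80 °C
Reagents that add atoms: none
Why: Stille cross-coupling, in which oxidative addition of the β-bromoenone to zerovalent palladium, tin-to-palladium allyl transfer and reductive elimination at the unsubstituted allyl terminus should give the linear prenyl enone; no stereocentre is formed.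

**Step 2**
Reactants: 3 3-(3-methylbut-2-en-1-yl)cyclopent-2-en-1-one
Product: 5 triethyl{[(3R)-3-methyl-3-(3-methylbut-2-en-1-yl)cyclopent-1-en-1-yl]oxy}silane, via dimethylaluminium enolate 4 (not isolated)
Conditions: Me3Al, Cu(OTf)2 (5 mol%), chiral sulfonate-bearing imidazolinium salt (NHC precursor, 6 mol%), THF, −78 °C; then Et3SiOTf, −78 → 0 °C
Reagents that add atoms: trimethylaluminium, C[Al](C)C; triethylsilyl trifluoromethanesulfonate, CC[Si](CC)(CC)OS(=O)(=O)C(F)(F)F
Why: Copper-catalysed asymmetric conjugate addition of methyl to a β-alkyl cyclopentenone sets the quaternary C1 (R) under control of the chiral carbene ligand, and O-silylation of the regiodefined aluminium enolate fixes the C4=C5 enol ether.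

**Step 3**
Reactants: 5 triethyl{[(3R)-3-methyl-3-(3-methylbut-2-en-1-yl)cyclopent-1-en-1-yl]oxy}silane; 6 prop-2-enal (acrolein)
Product: 8 (2S,3R)-2-[(1S)-1-hydroxyprop-2-en-1-yl]-3-methyl-3-(3-methylbut-2-en-1-yl)cyclopentan-1-one, via trichlorosilyl aldolate 7 (not isolated)
Conditions: SiCl4 (1.5 equiv), chiral 2,2'-binaphthyldiamine-derived bisphosphoramide (5 mol%), i-Pr2NEt (10 mol%), CH2Cl2, −78 °C; aq. NaHCO3
Reagents that add atoms: none
Why: Lewis-base-catalysed Mukaiyama aldol in which the chiral phosphoramide-bound chlorosilyl cation activates acrolein, Re-face attack should set C6 (S) and the anti-selective open transition state of the cyclic enol ether should set C5 (S), so that catalyst control overrides the weak methyl/prenyl facial bias of C1.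

**Step 4**
Reactants: 8 (2S,3R)-2-[(1S)-1-hydroxyprop-2-en-1-yl]-3-methyl-3-(3-methylbut-2-en-1-yl)cyclopentan-1-one
Product: 9 (1R,2S,3R)-2-[(1S)-1-hydroxyprop-2-en-1-yl]-3-methyl-3-(3-methylbut-2-en-1-yl)-1-(propan-2-yl)cyclopentan-1-ol
Conditions: anhydrous CeCl3 (3.5 equiv), i-PrMgCl (3.5 equiv), THF, −78 → 0 °C; aq. NH4Cl
Reagents that add atoms: isopropylmagnesium chloride, CC(C)[Mg]Cl
Why: Organocerium 1,2-addition to a hindered, enolisable β-hydroxy ketone, in which isopropyl should add to the carbonyl face anti to the adjacent C5 hydroxyallyl group (also the open face of the cerium chelate between the C6 alkoxide and the ketone), placing the C4 hydroxyl cis to the C5 side chain (C4 R).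

**Step 5**
Reactants: 9 (1R,2S,3R)-2-[(1S)-1-hydroxyprop-2-en-1-yl]-3-methyl-3-(3-methylbut-2-en-1-yl)-1-(propan-2-yl)cyclopentan-1-ol; 10 4-methoxybenzoyl chloride
Product: 11 (1S)-1-[(1S,2R,5R)-2-hydroxy-5-methyl-5-(3-methylbut-2-en-1-yl)-2-(propan-2-yl)cyclopentyl]prop-2-en-1-yl 4-methoxybenzoate
Conditions: Et3N, DMAP (0.2 equiv), CH2Cl2, 0 °C → rt
Reagents that add atoms: none
Why: DMAP-catalysed acylation should be selective for the secondary allylic C6 hydroxyl because the tertiary C4 hydroxyl is inert under these conditions; no stereocentre is touched.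

**Step 6**
Reactants: 11 (1S)-1-[(1S,2R,5R)-2-hydroxy-5-methyl-5-(3-methylbut-2-en-1-yl)-2-(propan-2-yl)cyclopentyl]prop-2-en-1-yl 4-methoxybenzoate
Product: 12 (1S)-1-[(1S,2R,5R)-5-{[(2R)-3,3-dimethyloxiran-2-yl]methyl}-2-hydroxy-5-methyl-2-(propan-2-yl)cyclopentyl]prop-2-en-1-yl 4-methoxybenzoate
Conditions: D-fructose-derived ketone catalyst (30 mol%), Oxone, K2CO3, Bu4NHSO4, MeCN–dimethoxymethane–aq. Na2B4O7 buffer, 0 °C
Reagents that add atoms: potassium peroxymonosulfate (active component of Oxone), [K+].[O-]S(=O)(=O)OO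
Why: Shi epoxidation, in which the chiral dioxirane should epoxidise the electron-rich trisubstituted prenyl olefin in preference to the monosubstituted allylic-ester vinyl group and, through its spiro transition state, set C9 (R) by reagent control.

**Step 7**
Reactants: 12 (1S)-1-[(1S,2R,5R)-5-{[(2R)-3,3-dimethyloxiran-2-yl]methyl}-2-hydroxy-5-methyl-2-(propan-2-yl)cyclopentyl]prop-2-en-1-yl 4-methoxybenzoate
Product: 13 (1S)-1-[(1S,2R,5R)-2-hydroxy-5-[(2R)-2-hydroxy-3-methylbut-3-en-1-yl]-5-methyl-2-(propan-2-yl)cyclopentyl]prop-2-en-1-yl 4-methoxybenzoate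
Conditions: Cp2TiCl2 (2.2 equiv), Mn dust, THF, rt; then 1 M HCl
Reagents that add atoms: none
Why: Titanocene-mediated radical isomerisation of a trisubstituted epoxide, in which trivalent titanium opens the tertiary C8–O bond homolytically, a second equivalent traps the tertiary radical and β-hydride elimination toward a methyl group gives the isopropenyl carbinol; the C9–O bond is never broken, so C9 (R) is retained.

**Step 8**
Reactants: 13 (1S)-1-[(1S,2R,5R)-2-hydroxy-5-[(2R)-2-hydroxy-3-methylbut-3-en-1-yl]-5-methyl-2-(propan-2-yl)cyclopentyl]prop-2-en-1-yl 4-methoxybenzoate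
Product: 14 (3R,3aS,4S,7R,8aR)-3,7-dihydroxy-6,8a-dimethyl-3-(propan-2-yl)-1,2,3,3a,4,7,8,8a-octahydroazulen-4-yl 4-methoxybenzoate
Conditions: second-generation Grubbs catalyst (5 mol%), 2,6-dichloro-1,4-benzoquinone (10 mol%), degassed toluene (0.005 M), 80 °C
Reagents that add atoms: none
Why: Olefin metathesis by the Chauvin mechanism: the ruthenium alkylidene initiates at the monosubstituted vinyl group on C6, the resulting C7 alkylidene adds to the 1,1-disubstituted isopropenyl olefin at C8 in a [2+2] step, and the ruthenacyclobutane collapses to the C7=C8 bond and a ruthenium methylidene that leaves as ethene. The closest known reaction type is ring-closing metathesis of a vinyl and a 2-propenyl group to the trisubstituted cycloheptene of trans-fused hydroazulene terpenoids. Ring B closes as a seven-membered carbocycle by ring-closing olefin metathesis onto the preformed trans-1,2-disubstituted cyclopentane, and the ring enforces the Z olefin. No stereocentre is created, and C1, C4, C5, C6 and C9 are untouched because no bond at these carbons is made or broken. The step needs cyclisation to win over intermolecular metathesis and over ruthenium hydride isomerisation of the C9 allylic alcohol; high dilution, the vicinal trans arms held close on the cyclopentane, and the benzoquinone additive should secure this.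

**Compound list**
1 | 3-bromocyclopent-2-en-1-one | O=C1C=C(Br)CC1 | starting material
2 | tributyl(3-methylbut-2-en-1-yl)stannane | CCCC[Sn](CCCC)(CCCC)CC=C(C)C | starting material
3 | 3-(3-methylbut-2-en-1-yl)cyclopent-2-en-1-one | O=C1C=C(CC=C(C)C)CC1 | intermediate
4 | dimethyl{[(3R)-3-methyl-3-(3-methylbut-2-en-1-yl)cyclopent-1-en-1-yl]oxy}alumane (dimethylaluminium enolate, not isolated) | C[Al](C)OC1=C[C@@](C)(CC=C(C)C)CC1 | intermediate
5 | triethyl{[(3R)-3-methyl-3-(3-methylbut-2-en-1-yl)cyclopent-1-en-1-yl]oxy}silane | CC[Si](CC)(CC)OC1=C[C@@](C)(CC=C(C)C)CC1 | intermediate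
6 | prop-2-enal (acrolein) | C=CC=O | starting material
7 | trichloro{(1S)-1-[(1S,2R)-2-methyl-2-(3-methylbut-2-en-1-yl)-5-oxocyclopentyl]prop-2-en-1-yloxy}silane (trichlorosilyl aldolate, not isolated) | Cl[Si](Cl)(Cl)O[C@@H](C=C)[C@H]1C(=O)CC[C@]1(C)CC=C(C)C | intermediate
8 | (2S,3R)-2-[(1S)-1-hydroxyprop-2-en-1-yl]-3-methyl-3-(3-methylbut-2-en-1-yl)cyclopentan-1-one | O[C@@H](C=C)[C@H]1C(=O)CC[C@]1(C)CC=C(C)C | intermediate
9 | (1R,2S,3R)-2-[(1S)-1-hydroxyprop-2-en-1-yl]-3-methyl-3-(3-methylbut-2-en-1-yl)-1-(propan-2-yl)cyclopentan-1-ol | O[C@@H](C=C)[C@H]1[C@](O)(C(C)C)CC[C@]1(C)CC=C(C)C | intermediate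
10 | 4-methoxybenzoyl chloride | COc1ccc(cc1)C(Cl)=O | starting material
11 | (1S)-1-[(1S,2R,5R)-2-hydroxy-5-methyl-5-(3-methylbut-2-en-1-yl)-2-(propan-2-yl)cyclopentyl]prop-2-en-1-yl 4-methoxybenzoate | COc1ccc(cc1)C(=O)O[C@@H](C=C)[C@H]1[C@](O)(C(C)C)CC[C@]1(C)CC=C(C)C | intermediate
12 | (1S)-1-[(1S,2R,5R)-5-{[(2R)-3,3-dimethyloxiran-2-yl]methyl}-2-hydroxy-5-methyl-2-(propan-2-yl)cyclopentyl]prop-2-en-1-yl 4-methoxybenzoate | COc1ccc(cc1)C(=O)O[C@@H](C=C)[C@H]1[C@](O)(C(C)C)CC[C@]1(C)C[C@H]2OC2(C)C | intermediate
13 | (1S)-1-[(1S,2R,5R)-2-hydroxy-5-[(2R)-2-hydroxy-3-methylbut-3-en-1-yl]-5-methyl-2-(propan-2-yl)cyclopentyl]prop-2-en-1-yl 4-methoxybenzoate | COc1ccc(cc1)C(=O)O[C@@H](C=C)[C@H]1[C@](O)(C(C)C)CC[C@]1(C)C[C@@H](O)C(C)=C | intermediate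
14 | (3R,3aS,4S,7R,8aR)-3,7-dihydroxy-6,8a-dimethyl-3-(propan-2-yl)-1,2,3,3a,4,7,8,8a-octahydroazulen-4-yl 4-methoxybenzoate | COc1ccc(C(=O)O[C@H]2C=C(C)[C@H](O)C[C@@]3(C)CC[C@@](O)(C(C)C)[C@H]23)cc1 | target

**Step count and risks**
Total step count: 8. Longest linear sequence: 8 steps (1 → 14).

Most likely to fail, in order:

Step 4. The cerium aldolate of 8 may undergo retro-aldol cleavage, the hindered ketone may be enolised toward C3 or reduced by β-hydride transfer instead of being alkylated, and facial selectivity may be incomplete. Fallback: setting out from 8, the C6 hydroxyl is first silylated (Et3SiCl, imidazole, DMF) to the triethylsilyl ether of the aldol F1, which cannot fragment. Isopropyllithium premixed with anhydrous CeCl3 (THF, −78 °C) is then added anti to the silyloxyallyl group to give the tertiary alcohol silyl ether F2. Bu4NF in THF removes the silyl group and the route is rejoined at 9.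

Step 3. The enol ether may be attacked on the face cis to the prenyl arm, anti selectivity may erode in the open transition state next to the quaternary carbon, and acrolein may oligomerise under the chlorosilane. Fallback: setting out from 5, silicon exchange with SiCl4 and catalytic Hg(OAc)2 gives the trichlorosilyl enolate F3. Under a chiral stilbene-1,2-diamine-derived phosphoramide (10 mol%, CH2Cl2, −78 °C) this adds to acrolein through a closed six-membered transition state on hexacoordinate silicon, in which the (E)-enolate geometry enforces the anti relationship and the bound Lewis base selects the face. The route is rejoined at 7, which is hydrolysed to 8 as before.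

Step 7. The tertiary radical may be reduced to the saturated carbinol instead of eliminating, elimination may give the wrong olefin, or the allylic ester may be attacked by the low-valent metal. Fallback: setting out from 11, a Schenck ene reaction with singlet oxygen (O2, tetraphenylporphyrin, visible light, CH2Cl2, 0 °C) converts the prenyl group into the secondary allylic hydroperoxide F4 (both C9 epimers). Kornblum–DeLaMare dehydration (Ac2O, pyridine) gives the isopropenyl ketone F5. CBS reduction with the (S)-oxazaborolidine and BH3·SMe2 (THF, −30 °C), the isopropenyl group acting as the large substituent, sets C9 (R) and the route is rejoined at 13.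

**Further compounds**
F1 | step 4 | (2S,3R)-3-methyl-3-(3-methylbut-2-en-1-yl)-2-{(1S)-1-[(triethylsilyl)oxy]prop-2-en-1-yl}cyclopentan-1-one | CC[Si](CC)(CC)O[C@@H](C=C)[C@H]1C(=O)CC[C@]1(C)CC=C(C)C
F2 | step 4 | (1R,2S,3R)-3-methyl-3-(3-methylbut-2-en-1-yl)-1-(propan-2-yl)-2-{(1S)-1-[(triethylsilyl)oxy]prop-2-en-1-yl}cyclopentan-1-ol | CC[Si](CC)(CC)O[C@@H](C=C)[C@H]1[C@](O)(C(C)C)CC[C@]1(C)CC=C(C)C
F3 | step 3 | trichloro{[(3R)-3-methyl-3-(3-methylbut-2-en-1-yl)cyclopent-1-en-1-yl]oxy}silane | Cl[Si](Cl)(Cl)OC1=C[C@@](C)(CC=C(C)C)CC1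
F4 | step 7 | (1S)-1-[(1S,2R,5R)-5-(2-hydroperoxy-3-methylbut-3-en-1-yl)-2-hydroxy-5-methyl-2-(propan-2-yl)cyclopentyl]prop-2-en-1-yl 4-methoxybenzoate (both epimers at the hydroperoxy carbon) | COc1ccc(cc1)C(=O)O[C@@H](C=C)[C@H]1[C@](O)(C(C)C)CC[C@]1(C)CC(OO)C(C)=C
F5 | step 7 | (1S)-1-[(1S,2R,5R)-2-hydroxy-5-methyl-5-(3-methyl-2-oxobut-3-en-1-yl)-2-(propan-2-yl)cyclopentyl]prop-2-en-1-yl 4-methoxybenzoate | COc1ccc(cc1)C(=O)O[C@@H](C=C)[C@H]1[C@](O)(C(C)C)CC[C@]1(C)CC(=O)C(C)=C
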